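**Retrosynthetic overview**
1. Target 32 is cut at the quaternary carbon C3′: a copper-catalysed enantioselective SN2′ coupling joins allylic phosphate 10 to the E-alkenylalane made from alkyne 30. This one step gives the quaternary centre, the vinyl group and the E-alkene.
2. Phosphate 10 comes from enone 4 by methyl conjugate addition, trans-selective Mukaiyama–Michael addition to but-3-en-2-one, HWE olefination, methylenation, reduction and phosphorylation.
3. Enone 4 comes from 3,4-dimethylanisole (1): Birch dearomatisation to the achiral β,γ-enone 3, then a catalytic enantioselective isomerisation that fixes the ring methyl stereocentre (key step). The only ring is never formed; it is the benzene ring of 1.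
4. Alkyne 30 comes from isopropyl boronic ester 11 by eight reagent-controlled boronic ester homologations (four CH(CH3), four CH2) and a deborylative alkynylation.

Assumption: small reagents that deliver atoms (MeMgBr, but-3-en-2-one, the phosphonate, CH2Br2, ethyl 2,4,6-triisopropylbenzoate, ClCH2I, bromoethene) are listed with SMILES and not numbered; they, both sparteine enantiomers and 11 are taken as commercial.
Locants in the Why lines: ring C1–C6 and side chain C1′–C15′ as in the name of 32; for 3–6 the ketone numbering is used.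

**Route**

Step 1
Reactants: 1 3,4-dimethylanisole
Product: 3 3,4-dimethylcyclohex-3-en-1-one, via dienol ether 2 (not isolated)
Conditions: Li, NH3(l), THF, t-BuOH, −78 → −33 °C; NH4Cl; then (CO2H)2, MeOH–H2O, rt
Reagents that add atoms: water (O)
Why: Birch reduction protonates the two ring carbons that carry neither OMe nor methyl (dearomatisation), and mild enol ether hydrolysis stops at the unconjugated β,γ-enone, an achiral ketone in which the future ring stereocentre is still an sp2 carbon.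

Step 2
Reactants: 3 3,4-dimethylcyclohex-3-en-1-one
Product: 4 (4S)-3,4-dimethylcyclohex-2-en-1-one
Conditions: 9-amino-9-deoxy-epi-quinine or 9-amino-9-deoxy-epi-quinidine (10 mol %; the pseudoenantiomer that delivers the S enone), CF3CO2H (20 mol %), toluene, −25 °C
Reagents that add atoms: none
Why: Proposed new method: the primary amine forms a dienamine with 3 and the protonated quinuclidine of the same catalyst returns the proton to one face of the γ-carbon C4, so conjugation drives an enantioselective proton-transfer isomerisation that sets the ring methyl stereocentre as S; the closest known reaction type is the amine-catalysed asymmetric isomerisation of 4-substituted cyclohex-3-enones, which lack the extra 3-methyl group.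

Step 3
Reactants: 4 (4S)-3,4-dimethylcyclohex-2-en-1-one
Product: 5 trimethyl{[(4S)-3,3,4-trimethylcyclohex-1-en-1-yl]oxy}silane
Conditions: MeMgBr, CuBr·SMe2 (5 mol %), TMSCl, HMPA, THF, −78 °C; Et3N, pentane work-up
Reagents that add atoms: methylmagnesium bromide (C[Mg]Br); chlorotrimethylsilane (C[Si](C)(C)Cl)
Why: TMSCl-accelerated copper-catalysed conjugate addition of the methyl Grignard reagent creates the gem-dimethyl carbon (not a stereocentre) and traps the enolate regiospecifically as the C1–C2 silyl enol ether, leaving C4 untouched.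

Step 4
Reactants: 5 trimethyl{[(4S)-3,3,4-trimethylcyclohex-1-en-1-yl]oxy}silane
Product: 6 (2R,4S)-3,3,4-trimethyl-2-(3-oxobutyl)cyclohexan-1-one
Conditions: but-3-en-2-one, BF3·OEt2, i-PrOH, MeNO2, −20 °C
Reagents that add atoms: but-3-en-2-one (CC(=O)C=C)
Why: Mukaiyama–Michael addition under kinetic, non-basic conditions: in the half-chair with the C4 methyl pseudoequatorial the enone approaches C2 axially and anti to the pseudoaxial C3 methyl, which places the new side chain trans to the C4 methyl.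

Step 5
Reactants: 6 (2R,4S)-3,3,4-trimethyl-2-(3-oxobutyl)cyclohexan-1-one
Product: 7 ethyl (2E)-3-methyl-5-[(1R,3S)-2,2,3-trimethyl-6-oxocyclohexyl]pent-2-enoate
Conditions: (EtO)2P(O)CH2CO2Et (1.3 equiv), NaH (1.2 equiv), THF, 0 °C → rt; E isomer separated from the minor Z isomer on silica
Reagents that add atoms: triethyl phosphonoacetate (CCOC(=O)CP(=O)(OCC)OCC)
Why: Horner–Wadsworth–Emmons olefination takes place at the unhindered methyl ketone, not at the ring carbonyl shielded by the neighbouring quaternary carbon, and gives mainly the E trisubstituted enoate (about 4:1, minor Z removed), the weakly basic phosphonate anion leaving the α-stereocentre intact.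

Step 6
Reactants: 7 ethyl (2E)-3-methyl-5-[(1R,3S)-2,2,3-trimethyl-6-oxocyclohexyl]pent-2-enoate
Product: 8 ethyl (2E)-3-methyl-5-[(1S,3S)-2,2,3-trimethyl-6-methylidenecyclohexyl]pent-2-enoate
Conditions: Zn, CH2Br2, TiCl4, THF (reagent pre-formed); then 7, CH2Cl2, 0 °C → rt
Reagents that add atoms: dibromomethane (BrCBr)
Why: Non-basic Lombardo–Takai methylenation converts the hindered, epimerisable ring ketone into the exocyclic alkene without touching the ester, the conjugated alkene or the adjacent stereocentre.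

Step 7
Reactants: 8 ethyl (2E)-3-methyl-5-[(1S,3S)-2,2,3-trimethyl-6-methylidenecyclohexyl]pent-2-enoate
Product: 9 (2E)-3-methyl-5-[(1S,3S)-2,2,3-trimethyl-6-methylidenecyclohexyl]pent-2-en-1-ol
Conditions: i-Bu2AlH (2.2 equiv), CH2Cl2, −78 °C; aqueous potassium sodium tartrate
Reagents that add atoms: none
Why: 1,2-Reduction of the α,β-unsaturated ester with the aluminium hydride gives the allylic alcohol with the E geometry and both isolated alkenes retained.

Step 8
Reactants: 9 (2E)-3-methyl-5-[(1S,3S)-2,2,3-trimethyl-6-methylidenecyclohexyl]pent-2-en-1-ol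
Product: 10 diethyl (2E)-3-methyl-5-[(1S,3S)-2,2,3-trimethyl-6-methylidenecyclohexyl]pent-2-en-1-yl phosphate
Conditions: ClP(O)(OEt)2, Et3N, DMAP (cat.), CH2Cl2, 0 °C
Reagents that add atoms: diethyl chlorophosphate (CCOP(=O)(Cl)OCC)
Why: O-Phosphorylation of the primary allylic alcohol installs the leaving group required for the copper-catalysed SN2′ coupling of step 18.

Step 9
Reactants: 11 4,4,5,5-tetramethyl-2-(propan-2-yl)-1,3,2-dioxaborolane
Product: 13 4,4,5,5-tetramethyl-2-[(2S)-3-methylbutan-2-yl]-1,3,2-dioxaborolane, via boronate complex 12 (not isolated)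
Conditions: ethyl 2,4,6-triisopropylbenzoate, s-BuLi, (+)-sparteine, Et2O, −78 °C; add 11; then 40 °C
Reagents that add atoms: ethyl 2,4,6-triisopropylbenzoate (CCOC(=O)c1c(C(C)C)cc(C(C)C)cc1C(C)C)
Why: Lithiation–borylation: the (R)-configured α-lithiated benzoate formed by (+)-sparteine-mediated deprotonation adds to boron with retention and the isopropyl group then migrates with inversion at the carbenoid carbon (stereospecific 1,2-metallate rearrangement), so C13′ is set by the reagent alone.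

Step 10
Reactants: 13 4,4,5,5-tetramethyl-2-[(2S)-3-methylbutan-2-yl]-1,3,2-dioxaborolane
Product: 15 2-[(2R)-2,3-dimethylbutyl]-4,4,5,5-tetramethyl-1,3,2-dioxaborolane, via boronate complex 14 (not isolated)
Conditions: ClCH2I, n-BuLi, Et2O, −78 °C → rt
Reagents that add atoms: chloroiodomethane (ClCI)
Why: Matteson homologation: chloromethyllithium generated in the presence of 13 forms the boronate and the sec-alkyl group migrates with retention and loss of chloride, inserting C12′ as a CH2 group.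

Step 11
Reactants: 15 2-[(2R)-2,3-dimethylbutyl]-4,4,5,5-tetramethyl-1,3,2-dioxaborolane
Product: 17 2-[(3R)-3,4-dimethylpentyl]-4,4,5,5-tetramethyl-1,3,2-dioxaborolane, via boronate complex 16 (not isolated)
Conditions: ClCH2I, n-BuLi, Et2O, −78 °C → rt
Reagents that add atoms: chloroiodomethane (ClCI)
Why: A second Matteson homologation of the same type inserts C11′ without touching the C13′ stereocentre.

Step 12
Reactants: 17 2-[(3R)-3,4-dimethylpentyl]-4,4,5,5-tetramethyl-1,3,2-dioxaborolane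
Product: 19 2-[(2S,5R)-5,6-dimethylheptan-2-yl]-4,4,5,5-tetramethyl-1,3,2-dioxaborolane, via boronate complex 18 (not isolated)
Conditions: ethyl 2,4,6-triisopropylbenzoate, s-BuLi, (+)-sparteine, Et2O, −78 °C; add 17; then 40 °C
Reagents that add atoms: ethyl 2,4,6-triisopropylbenzoate (CCOC(=O)c1c(C(C)C)cc(C(C)C)cc1C(C)C)
Why: Lithiation–borylation as in step 9 with the (R)-carbenoid sets C10′ by reagent control, independent of the remote C13′ centre.

Step 13
Reactants: 19 2-[(2S,5R)-5,6-dimethylheptan-2-yl]-4,4,5,5-tetramethyl-1,3,2-dioxaborolane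
Product: 21 4,4,5,5-tetramethyl-2-[(2S,3S,6R)-3,6,7-trimethyloctan-2-yl]-1,3,2-dioxaborolane, via boronate complex 20 (not isolated)
Conditions: ethyl 2,4,6-triisopropylbenzoate, s-BuLi, (+)-sparteine, Et2O, −78 °C; add 19; then 40 °C
Reagents that add atoms: ethyl 2,4,6-triisopropylbenzoate (CCOC(=O)c1c(C(C)C)cc(C(C)C)cc1C(C)C)
Why: Lithiation–borylation on the secondary boronic ester (retention at the migrating C10′, inversion at the carbenoid carbon) sets C9′ and so gives the anti vicinal dimethyl pair under pure reagent control.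

Step 14
Reactants: 21 4,4,5,5-tetramethyl-2-[(2S,3S,6R)-3,6,7-trimethyloctan-2-yl]-1,3,2-dioxaborolane
Product: 23 4,4,5,5-tetramethyl-2-[(2R,3S,6R)-2,3,6,7-tetramethyloctyl]-1,3,2-dioxaborolane, via boronate complex 22 (not isolated)
Conditions: ClCH2I, n-BuLi, Et2O, −78 °C → rt
Reagents that add atoms: chloroiodomethane (ClCI)
Why: Matteson homologation inserts C8′ as CH2, the C9′ stereocentre migrating from boron to carbon with retention.

Step 15
Reactants: 23 4,4,5,5-tetramethyl-2-[(2R,3S,6R)-2,3,6,7-tetramethyloctyl]-1,3,2-dioxaborolane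
Product: 25 4,4,5,5-tetramethyl-2-[(3R,4S,7R)-3,4,7,8-tetramethylnonyl]-1,3,2-dioxaborolane, via boronate complex 24 (not isolated)
Conditions: ClCH2I, n-BuLi, Et2O, −78 °C → rt
Reagents that add atoms: chloroiodomethane (ClCI)
Why: Matteson homologation inserts C7′ as CH2 and leaves all three stereocentres untouched.

Step 16
Reactants: 25 4,4,5,5-tetramethyl-2-[(3R,4S,7R)-3,4,7,8-tetramethylnonyl]-1,3,2-dioxaborolane
Product: 27 4,4,5,5-tetramethyl-2-[(2R,5R,6S,9R)-5,6,9,10-tetramethylundecan-2-yl]-1,3,2-dioxaborolane, via boronate complex 26 (not isolated)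
Conditions: ethyl 2,4,6-triisopropylbenzoate, s-BuLi, (−)-sparteine, Et2O, −78 °C; add 25; then 40 °C
Reagents that add atoms: ethyl 2,4,6-triisopropylbenzoate (CCOC(=O)c1c(C(C)C)cc(C(C)C)cc1C(C)C)
Why: Lithiation–borylation with the enantiomeric (S)-carbenoid from (−)-sparteine sets C6′ as the secondary boronic ester.

Step 17
Reactants: 27 4,4,5,5-tetramethyl-2-[(2R,5R,6S,9R)-5,6,9,10-tetramethylundecan-2-yl]-1,3,2-dioxaborolane
Product: 30 (3R,6R,7S,10R)-3,6,7,10,11-pentamethyldodec-1-yne, via bromovinyl boronate complex 28 (not isolated), via 2-bromoalkene 29 (not isolated)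
Conditions: bromoethene, LiN(i-Pr)2 (LDA), THF, −78 °C; I2, NaOMe, MeOH, −78 °C → rt; then Bu4NF (TBAF), THF, rt
Reagents that add atoms: bromoethene (C=CBr)
Why: Zweifel-type alkenylation (α-lithiated vinyl bromide adds to boron, iodine triggers 1,2-migration of the sec-alkyl group with retention and methoxide-assisted anti elimination) followed by fluoride-mediated dehydrobromination replaces boron by a terminal alkyne without loss of configuration at C6′.

Step 18
Reactants: 30 (3R,6R,7S,10R)-3,6,7,10,11-pentamethyldodec-1-yne; 10 diethyl (2E)-3-methyl-5-[(1S,3S)-2,2,3-trimethyl-6-methylidenecyclohexyl]pent-2-en-1-yl phosphate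
Product: 32 (1S,3S)-1-[(3S,4E,6R,9R,10S,13R)-3-ethenyl-3,6,9,10,13,14-hexamethylpentadec-4-en-1-yl]-2,2,3-trimethyl-6-methylidenecyclohexane, via alkenylalane 31 (not isolated)
Conditions: 30, i-Bu2AlH, hexanes, 55 °C; then 10, CuCl2·2H2O (5 mol %), 2-[(4R,5R)-3-mesityl-4,5-diphenyl-4,5-dihydroimidazol-3-ium-1-yl]benzenesulfonate (2.5 mol %), THF, −15 °C
Reagents that add atoms: none
Why: syn-Hydroalumination gives the E-alkenylalane, whose alkenyl group is delivered by the chiral sulfonate-bridged NHC–copper catalyst to the γ-carbon of the allylic phosphate (enantioselective SN2′ allylic substitution, as known for geranyl-type phosphates), forming the C3′ quaternary centre under catalyst control together with the vinyl group and the E-alkene.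

**Compound list**
1 | 3,4-dimethylanisole | COc1ccc(C)c(C)c1 | starting material
2 | 1-methoxy-4,5-dimethylcyclohexa-1,4-diene | COC1=CCC(C)=C(C)C1 | intermediate
3 | 3,4-dimethylcyclohex-3-en-1-one | O=C1CCC(C)=C(C)C1 | intermediate
4 | (4S)-3,4-dimethylcyclohex-2-en-1-one | C[C@H]1CCC(=O)C=C1C | intermediate
5 | trimethyl{[(4S)-3,3,4-trimethylcyclohex-1-en-1-yl]oxy}silane | C[C@H]1CCC(O[Si](C)(C)C)=CC1(C)C | intermediate
6 | (2R,4S)-3,3,4-trimethyl-2-(3-oxobutyl)cyclohexan-1-one | CC(=O)CC[C@H]1C(=O)CC[C@H](C)C1(C)C | intermediate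
7 | ethyl (2E)-3-methyl-5-[(1R,3S)-2,2,3-trimethyl-6-oxocyclohexyl]pent-2-enoate | CCOC(=O)/C=C(\C)CC[C@H]1C(=O)CC[C@H](C)C1(C)C | intermediate
8 | ethyl (2E)-3-methyl-5-[(1S,3S)-2,2,3-trimethyl-6-methylidenecyclohexyl]pent-2-enoate | CCOC(=O)/C=C(\C)CC[C@H]1C(=C)CC[C@H](C)C1(C)C | intermediate
9 | (2E)-3-methyl-5-[(1S,3S)-2,2,3-trimethyl-6-methylidenecyclohexyl]pent-2-en-1-ol | OC/C=C(\C)CC[C@H]1C(=C)CC[C@H](C)C1(C)C | intermediate
10 | diethyl (2E)-3-methyl-5-[(1S,3S)-2,2,3-trimethyl-6-methylidenecyclohexyl]pent-2-en-1-yl phosphate | CCOP(=O)(OCC)OC/C=C(\C)CC[C@H]1C(=C)CC[C@H](C)C1(C)C | intermediate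
11 | 4,4,5,5-tetramethyl-2-(propan-2-yl)-1,3,2-dioxaborolane | CC(C)B1OC(C)(C)C(C)(C)O1 | starting material
12 | lithium [(1R)-1-(2,4,6-triisopropylbenzoyloxy)ethyl](propan-2-yl)(pinacolato)borate | [Li+].CC(C)[B-]1(OC(C)(C)C(C)(C)O1)[C@H](C)OC(=O)c1c(C(C)C)cc(C(C)C)cc1C(C)C | intermediate
13 | 4,4,5,5-tetramethyl-2-[(2S)-3-methylbutan-2-yl]-1,3,2-dioxaborolane | CC(C)[C@H](C)B1OC(C)(C)C(C)(C)O1 | intermediate
14 | lithium (chloromethyl)[(2S)-3-methylbutan-2-yl](pinacolato)borate | [Li+].CC(C)[C@H](C)[B-]1(CCl)OC(C)(C)C(C)(C)O1 | intermediate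
15 | 2-[(2R)-2,3-dimethylbutyl]-4,4,5,5-tetramethyl-1,3,2-dioxaborolane | CC(C)[C@H](C)CB1OC(C)(C)C(C)(C)O1 | intermediate
16 | lithium (chloromethyl)[(2R)-2,3-dimethylbutyl](pinacolato)borate | [Li+].CC(C)[C@H](C)C[B-]1(CCl)OC(C)(C)C(C)(C)O1 | intermediate
17 | 2-[(3R)-3,4-dimethylpentyl]-4,4,5,5-tetramethyl-1,3,2-dioxaborolane | CC(C)[C@H](C)CCB1OC(C)(C)C(C)(C)O1 | intermediate
18 | lithium [(3R)-3,4-dimethylpentyl][(1R)-1-(2,4,6-triisopropylbenzoyloxy)ethyl](pinacolato)borate | [Li+].CC(C)[C@H](C)CC[B-]1(OC(C)(C)C(C)(C)O1)[C@H](C)OC(=O)c1c(C(C)C)cc(C(C)C)cc1C(C)C | intermediate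
19 | 2-[(2S,5R)-5,6-dimethylheptan-2-yl]-4,4,5,5-tetramethyl-1,3,2-dioxaborolane | CC(C)[C@H](C)CC[C@H](C)B1OC(C)(C)C(C)(C)O1 | intermediate
20 | lithium [(2S,5R)-5,6-dimethylheptan-2-yl][(1R)-1-(2,4,6-triisopropylbenzoyloxy)ethyl](pinacolato)borate | [Li+].CC(C)[C@H](C)CC[C@H](C)[B-]1(OC(C)(C)C(C)(C)O1)[C@H](C)OC(=O)c1c(C(C)C)cc(C(C)C)cc1C(C)C | intermediate
21 | 4,4,5,5-tetramethyl-2-[(2S,3S,6R)-3,6,7-trimethyloctan-2-yl]-1,3,2-dioxaborolane | CC(C)[C@H](C)CC[C@H](C)[C@H](C)B1OC(C)(C)C(C)(C)O1 | intermediate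
22 | lithium (chloromethyl)[(2S,3S,6R)-3,6,7-trimethyloctan-2-yl](pinacolato)borate | [Li+].CC(C)[C@H](C)CC[C@H](C)[C@H](C)[B-]1(CCl)OC(C)(C)C(C)(C)O1 | intermediate
23 | 4,4,5,5-tetramethyl-2-[(2R,3S,6R)-2,3,6,7-tetramethyloctyl]-1,3,2-dioxaborolane | CC(C)[C@H](C)CC[C@H](C)[C@H](C)CB1OC(C)(C)C(C)(C)O1 | intermediate
24 | lithium (chloromethyl)[(2R,3S,6R)-2,3,6,7-tetramethyloctyl](pinacolato)borate | [Li+].CC(C)[C@H](C)CC[C@H](C)[C@H](C)C[B-]1(CCl)OC(C)(C)C(C)(C)O1 | intermediate
25 | 4,4,5,5-tetramethyl-2-[(3R,4S,7R)-3,4,7,8-tetramethylnonyl]-1,3,2-dioxaborolane | CC(C)[C@H](C)CC[C@H](C)[C@H](C)CCB1OC(C)(C)C(C)(C)O1 | intermediate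
26 | lithium [(1S)-1-(2,4,6-triisopropylbenzoyloxy)ethyl][(3R,4S,7R)-3,4,7,8-tetramethylnonyl](pinacolato)borate | [Li+].CC(C)[C@H](C)CC[C@H](C)[C@H](C)CC[B-]1(OC(C)(C)C(C)(C)O1)[C@@H](C)OC(=O)c1c(C(C)C)cc(C(C)C)cc1C(C)C | intermediate
27 | 4,4,5,5-tetramethyl-2-[(2R,5R,6S,9R)-5,6,9,10-tetramethylundecan-2-yl]-1,3,2-dioxaborolane | CC(C)[C@H](C)CC[C@H](C)[C@H](C)CC[C@@H](C)B1OC(C)(C)C(C)(C)O1 | intermediate
28 | lithium (1-bromoethenyl)[(2R,5R,6S,9R)-5,6,9,10-tetramethylundecan-2-yl](pinacolato)borate | [Li+].C=C(Br)[B-]1(OC(C)(C)C(C)(C)O1)[C@H](C)CC[C@@H](C)[C@@H](C)CC[C@@H](C)C(C)C | intermediate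
29 | (3R,6R,7S,10R)-2-bromo-3,6,7,10,11-pentamethyldodec-1-ene | C=C(Br)[C@H](C)CC[C@@H](C)[C@@H](C)CC[C@@H](C)C(C)C | intermediate
30 | (3R,6R,7S,10R)-3,6,7,10,11-pentamethyldodec-1-yne | C#C[C@H](C)CC[C@@H](C)[C@@H](C)CC[C@@H](C)C(C)C | intermediate
31 | [(1E,3R,6R,7S,10R)-3,6,7,10,11-pentamethyldodec-1-en-1-yl]bis(2-methylpropyl)alumane | CC(C)C[Al](CC(C)C)/C=C/[C@H](C)CC[C@@H](C)[C@@H](C)CC[C@@H](C)C(C)C | intermediate
32 | (1S,3S)-1-[(3S,4E,6R,9R,10S,13R)-3-ethenyl-3,6,9,10,13,14-hexamethylpentadec-4-en-1-yl]-2,2,3-trimethyl-6-methylidenecyclohexane | C=C[C@@](C)(/C=C/[C@H](C)CC[C@@H](C)[C@@H](C)CC[C@@H](C)C(C)C)CC[C@H]1C(=C)CC[C@H](C)C1(C)C | target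

**Step count**
Total: 18 steps. Longest linear sequence: 10 steps (11 → 32, steps 9–18). The ring branch is 9 steps (steps 1–8 and 18).

**Three steps most likely to fail**

Step 2. The isomerisation has not been shown on a β,γ-enone with a fully substituted alkene, the reverse reaction can erode the ee, and I have not established which pseudoenantiomeric catalyst gives the S enone; the first run must settle that. The fallback sets out from 3 and comes back at 4. p-TsOH in benzene isomerises 3 to racemic 3,4-dimethylcyclohex-2-en-1-one F1. Reduction with (S)-2-methyl-CBS-oxazaborolidine and BH3·SMe2 then converts the two enantiomers into the diastereomeric allylic alcohols (1R,4S)-3,4-dimethylcyclohex-2-en-1-ol F2 and (1R,4R)-3,4-dimethylcyclohex-2-en-1-ol F3, which are separated on silica. MnO2 oxidation of F2 returns 4.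

Step 4. The nucleophilic carbon is next to a quaternary centre, but-3-en-2-one can polymerise, and the trans product is the kinetic one; by my estimate the cis ketone is about 1 kcal/mol more stable. The fallback sets out from 5 and comes back at 9, so it also bypasses the E/Z separation of step 5. MeLi in THF cleaves 5 to lithium (4S)-3,3,4-trimethylcyclohex-1-en-1-olate F4, which is alkylated axially by allyl bromide/HMPA to (2R,4S)-3,3,4-trimethyl-2-(prop-2-en-1-yl)cyclohexan-1-one F5. Zn/CH2Br2/TiCl4 methylenation gives (1S,3S)-2,2,3-trimethyl-6-methylidene-1-(prop-2-en-1-yl)cyclohexane F6. Aldehyde-selective Wacker oxidation of the monosubstituted alkene (PdCl2(PhCN)2, CuCl2·2H2O, AgNO2, O2, t-BuOH–MeNO2) gives 3-[(1S,3S)-2,2,3-trimethyl-6-methylidenecyclohexyl]propanal F7. The Ohira–Bestmann reagent with K2CO3 in MeOH gives (1S,3S)-1-(but-3-yn-1-yl)-2,2,3-trimethyl-6-methylidenecyclohexane F8. Negishi carboalumination (Me3Al, Cp2ZrCl2) gives dimethyl{(1E)-2-methyl-4-[(1S,3S)-2,2,3-trimethyl-6-methylidenecyclohexyl]but-1-en-1-yl}alumane F9, which is quenched in the flask with paraformaldehyde to give 9 as the pure E isomer.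

Step 18. The quaternary centre rests on catalyst control with a chiral, α-branched alkenylalane, and a few per cent of the C3′ epimer would be very hard to remove; the ligand enantiomer written is by analogy and is exchanged for its mirror image if the first run gives the 3′R epimer. The fallback sets out from 9 and 30 and comes back at 32; it builds the centre stereospecifically. Sharpless epoxidation of 9 (Ti(OiPr)4, D-(−)-diethyl tartrate, t-BuOOH, CH2Cl2, −20 °C) gives [(2R,3R)-3-methyl-3-{2-[(1S,3S)-2,2,3-trimethyl-6-methylidenecyclohexyl]ethyl}oxiran-2-yl]methanol F10. Alkyne 30 is metalated with Me3Al and catalytic Et3N to dimethyl[(3R,6R,7S,10R)-3,6,7,10,11-pentamethyldodec-1-yn-1-yl]alumane F11, used in excess (the surplus alkyne is recovered). F11 opens F10 at the tertiary epoxide carbon with inversion to give (2S,3R)-3-methyl-3-[(3R,6R,7S,10R)-3,6,7,10,11-pentamethyldodec-1-yn-1-yl]-5-[(1S,3S)-2,2,3-trimethyl-6-methylidenecyclohexyl]pentane-1,2-diol F12. Na in NH3(l) reduces the alkyne to (2S,3R)-3-methyl-3-[(1E,3R,6R,7S,10R)-3,6,7,10,11-pentamethyldodec-1-en-1-yl]-5-[(1S,3S)-2,2,3-trimethyl-6-methylidenecyclohexyl]pentane-1,2-diol F13. Garegg–Samuelsson deoxygenation of the terminal diol (Ph3P, I2, imidazole, toluene, reflux) gives the vinyl group and 32.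

**Further compounds**
F1 | step 2 | racemic 3,4-dimethylcyclohex-2-en-1-one | CC1CCC(=O)C=C1C
F2 | step 2 | (1R,4S)-3,4-dimethylcyclohex-2-en-1-ol | C[C@H]1CC[C@@H](O)C=C1C
F3 | step 2 | (1R,4R)-3,4-dimethylcyclohex-2-en-1-ol | C[C@@H]1CC[C@@H](O)C=C1C
F4 | step 4 | lithium (4S)-3,3,4-trimethylcyclohex-1-en-1-olate | [Li+].C[C@H]1CCC([O-])=CC1(C)C
F5 | step 4 | (2R,4S)-3,3,4-trimethyl-2-(prop-2-en-1-yl)cyclohexan-1-one | C=CC[C@H]1C(=O)CC[C@H](C)C1(C)C
F6 | step 4 | (1S,3S)-2,2,3-trimethyl-6-methylidene-1-(prop-2-en-1-yl)cyclohexane | C=CC[C@H]1C(=C)CC[C@H](C)C1(C)C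
F7 | step 4 | 3-[(1S,3S)-2,2,3-trimethyl-6-methylidenecyclohexyl]propanal | O=CCC[C@H]1C(=C)CC[C@H](C)C1(C)C
F8 | step 4 | (1S,3S)-1-(but-3-yn-1-yl)-2,2,3-trimethyl-6-methylidenecyclohexane | C#CCC[C@H]1C(=C)CC[C@H](C)C1(C)C
F9 | step 4 | dimethyl{(1E)-2-methyl-4-[(1S,3S)-2,2,3-trimethyl-6-methylidenecyclohexyl]but-1-en-1-yl}alumane | C[Al](C)/C=C(\C)CC[C@H]1C(=C)CC[C@H](C)C1(C)C
F10 | step 18 | [(2R,3R)-3-methyl-3-{2-[(1S,3S)-2,2,3-trimethyl-6-methylidenecyclohexyl]ethyl}oxiran-2-yl]methanol | OC[C@H]1O[C@]1(C)CC[C@H]2C(=C)CC[C@H](C)C2(C)C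
F11 | step 18 | dimethyl[(3R,6R,7S,10R)-3,6,7,10,11-pentamethyldodec-1-yn-1-yl]alumane | C[Al](C)C#C[C@H](C)CC[C@@H](C)[C@@H](C)CC[C@@H](C)C(C)C
F12 | step 18 | (2S,3R)-3-methyl-3-[(3R,6R,7S,10R)-3,6,7,10,11-pentamethyldodec-1-yn-1-yl]-5-[(1S,3S)-2,2,3-trimethyl-6-methylidenecyclohexyl]pentane-1,2-diol | OC[C@@H](O)[C@@](C)(C#C[C@H](C)CC[C@@H](C)[C@@H](C)CC[C@@H](C)C(C)C)CC[C@H]1C(=C)CC[C@H](C)C1(C)C
F13 | step 18 | (2S,3R)-3-methyl-3-[(1E,3R,6R,7S,10R)-3,6,7,10,11-pentamethyldodec-1-en-1-yl]-5-[(1S,3S)-2,2,3-trimethyl-6-methylidenecyclohexyl]pentane-1,2-diol | OC[C@@H](O)[C@@](C)(/C=C/[C@H](C)CC[C@@H](C)[C@@H](C)CC[C@@H](C)C(C)C)CC[C@H]1C(=C)CC[C@H](C)C1(C)C
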